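**Retrosynthetic overview**
1. The target is robinetinidol-(4α→8)-epigallocatechin. The last C–C bond made is the interflavan bond C4 (upper unit, ring C) to C8 (lower unit, ring D), by acid-mediated Friedel–Crafts union of the benzylated flavan-3,4-diol from (+)-dihydrorobinetin with penta-O-benzyl-epigallocatechin; nine benzyl ethers fall in the final hydrogenolysis.
2. The lower pyran (ring F: O1, C2, C3, C4, C4a, C8a) is cut at C3–C4 and at O1–C8a. It is made by a (3+3) annulation of the dilithio dianion of a β-hydroxy ester (O1–C2–C3 unit) with 2-bromo-4,6-bis(benzyloxy)benzyl bromide (C4–C4a–C8a unit).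
3. Enabling feature: in ring F, O1 and C3 stand 1,3 across the carbinol C2, and the C3 hydroxyl can stand in for a carboxyl carbon (Baeyer–Villiger, retention), so O1–C2–C3 is an aldol whose dianion is a C,O-bis-nucleophile. The benzylic C4H2 sits on C4a, ortho to the ether carbon C8a, so that side is an ortho-bromobenzyl bromide bis-electrophile.
4. Stereochemistry: lower C2 by asymmetric transfer hydrogenation; lower C3 anti by Fráter–Seebach alkylation, which becomes 2,3-cis on ring closure; upper C2 and C3 from the chiral pool; upper C4 by attack anti to the C3 hydroxyl.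
5. Ring order: rings A, C, B arrive intact in dihydrorobinetin, rings D and E are bought as arenes, and ring F is the only ring built (step 7).

Key step: step 7

Remark: flavan numbering is used; A, C, B are the benzo, pyran and pyrogallol rings of the upper unit and D, F, E those of the lower unit. (+)-Dihydrorobinetin (2R,3R) is taken as a purchasable natural flavanonol that supplies upper C2 and C3.

**Route**

Step 1
Reactants: 1 methyl 3,4,5-tris(benzyloxy)benzoate
Product: 2 ethyl 3-oxo-3-[3,4,5-tris(benzyloxy)phenyl]propanoate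
Conditions: EtOAc (2 equiv), LiN(SiMe3)2 (3 equiv), THF, −78 to 0 °C; then 1 M HCl
Reagents that add atoms: ethyl acetate, CCOC(C)=O
Why: Crossed Claisen condensation of the lithium enolate of ethyl acetate with a non-enolisable aryl ester, driven to completion by deprotonation of the β-keto ester formed.

Step 2
Reactants: 2 ethyl 3-oxo-3-[3,4,5-tris(benzyloxy)phenyl]propanoate
Product: 3 ethyl (3S)-3-hydroxy-3-[3,4,5-tris(benzyloxy)phenyl]propanoate
Conditions: RuCl(p-cymene)[(S,S)-TsDPEN] (1 mol%), HCO2H/Et3N (5:2), DMF, 40 °C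
Reagents that add atoms: none
Why: Noyori-type asymmetric transfer hydrogenation of an aryl ketone, in which the (S,S)-catalyst should give the (S)-carbinol (the future C2 of ring F) as it does for simple aryl ketones, with benzyl ethers inert.

Step 3
Reactants: 4 5-bromoresorcinol (5-bromobenzene-1,3-diol)
Product: 5 1-bromo-3,5-bis(benzyloxy)benzene
Conditions: BnBr (2.2 equiv), K2CO3, DMF, 60 °C
Reagents that add atoms: benzyl bromide, BrCc1ccccc1
Why: Williamson ether synthesis on both phenols.

Step 4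
Reactants: 5 1-bromo-3,5-bis(benzyloxy)benzene
Product: 7 2-bromo-4,6-bis(benzyloxy)benzaldehyde, via aryl iminium salt 6 (not isolated)
Conditions: POCl3 (1.5 equiv), DMF, 0 to 80 °C; then H2O, 50 °C
Reagents that add atoms: N,N-dimethylformamide, CN(C)C=O; water, O
Why: Vilsmeier–Haack formylation, which should go para to one benzyloxy group and ortho to the other (between Br and OBn) rather than into the site between the two ethers, placing the future C4 next to the bromine-bearing C8a.

Step 5
Reactants: 7 2-bromo-4,6-bis(benzyloxy)benzaldehyde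
Product: 8 [2-bromo-4,6-bis(benzyloxy)phenyl]methanol
Conditions: NaBH4, THF/MeOH, 0 °C
Reagents that add atoms: none
Why: Borohydride reduction of the aldehyde, which leaves the aryl bromide and the ethers untouched.

Step 6
Reactants: 8 [2-bromo-4,6-bis(benzyloxy)phenyl]methanol
Product: 9 1-bromo-2-(bromomethyl)-3,5-bis(benzyloxy)benzene
Conditions: PBr3 (0.4 equiv), Et2O, 0 °C; crude bromide used at once
Reagents that add atoms: phosphorus tribromide, BrP(Br)Br
Why: Conversion of an electron-rich benzylic alcohol into the bromide via its phosphite ester; the labile product is not stored.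

Step 7
Reactants: 3 ethyl (3S)-3-hydroxy-3-[3,4,5-tris(benzyloxy)phenyl]propanoate; 9 1-bromo-2-(bromomethyl)-3,5-bis(benzyloxy)benzene
Product: 12 ethyl (2S,3R)-5,7-bis(benzyloxy)-2-[3,4,5-tris(benzyloxy)phenyl]chromane-3-carboxylate (2,3-cis), via dilithio dianion 10 (not isolated), via lithium alkoxide 11 (not isolated)
Conditions: LiN(iPr)2 (2.05 equiv), THF, −78 to −20 °C; 9 (1.05 equiv), −78 to −10 °C; then Pd2(dba)3 (2.5 mol%), 2-(di-tert-butylphosphino)-1,1'-binaphthyl (6 mol%), toluene, 50 °C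
Reagents that add atoms: none
Why: Proposed new method: LiN(iPr)2 turns 3 into the chelated dilithio alkoxide-enolate 10, whose carbon terminus (future C3) is benzylated by 9 from the face anti to the C2 aryl group (Fráter–Seebach alkylation), and the lithium alkoxide O1 left in 11 is then arylated at C8a by oxidative addition of zerovalent palladium into the C–Br bond, alkoxide exchange and C–O reductive elimination, so C3–C4 and O1–C8a form in one flask without work-up. The closest known reaction types are the anti-selective alkylation of β-hydroxy ester dianions with benzyl bromides and the palladium-catalysed intramolecular etherification of aryl bromides with secondary alkoxides to chromans; only their merger, with the lithium aldolate itself as coupling nucleophile, is new. Ring F closes in the second event as a six-membered ring by C–O reductive elimination from a seven-membered oxapalladacycle (formally a 6-exo attack of O1 on the arene carbon C8a). C2 comes in from 3 and no bond to it is made or broken, C3 is set by 1,2-induction from C2 through the lithium chelate, and the anti relation of O1 and C4 in the open chain becomes the 2,3-cis relation in the ring. The step needs C- over O-benzylation (the enolate carbon is the most nucleophilic site of the dianion), arylation of O1 only (it is the only alkoxide, and attack of C3 on C8a would give a four-membered ring) and survival of the aldolate (lithium counter-ion, an ester enolate as the poor leaving group of a retro-aldol, no free amide base once 9 is added, 50 °C ceiling).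

Step 8
Reactants: 12 ethyl (2S,3R)-5,7-bis(benzyloxy)-2-[3,4,5-tris(benzyloxy)phenyl]chromane-3-carboxylate
Product: 14 1-[(2S,3R)-5,7-bis(benzyloxy)-2-[3,4,5-tris(benzyloxy)phenyl]chroman-3-yl]ethan-1-one, via Weinreb amide 13 (not isolated)
Conditions: MeNH(OMe)·HCl (1.5 equiv), i-PrMgCl (3.0 equiv), THF, −20 °C; then MeMgBr (3 equiv), −20 to 0 °C; cold 1 M HCl
Reagents that add atoms: methylmagnesium bromide, C[Mg]Br
Why: Weinreb ketone synthesis run in one flask (magnesium amide aminolysis of the ester, then Grignard addition), in which both stages pass through chelated tetrahedral intermediates, so C3–H is not removed and the 2,3-cis relation should be kept.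

Step 9
Reactants: 14 1-[(2S,3R)-5,7-bis(benzyloxy)-2-[3,4,5-tris(benzyloxy)phenyl]chroman-3-yl]ethan-1-one
Product: 15 (2R,3R)-5,7-bis(benzyloxy)-2-[3,4,5-tris(benzyloxy)phenyl]chroman-3-yl acetate
Conditions: mCPBA (1.5 equiv), CH2Cl2, 0 °C to rt, dark
Reagents that add atoms: 3-chloroperoxybenzoic acid, OOC(=O)c1cccc(Cl)c1
Why: Baeyer–Villiger oxidation, in which the secondary ring carbon C3 migrates in preference to methyl and with retention, so the acetyl group becomes the C3 acetate with the cis configuration intact.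

Step 10
Reactants: 15 (2R,3R)-5,7-bis(benzyloxy)-2-[3,4,5-tris(benzyloxy)phenyl]chroman-3-yl acetate
Product: 16 (2R,3R)-5,7-bis(benzyloxy)-2-[3,4,5-tris(benzyloxy)phenyl]chroman-3-ol (penta-O-benzyl-(−)-epigallocatechin)
Conditions: K2CO3 (0.2 equiv), MeOH/THF, rt
Reagents that add atoms: none
Why: Base-catalysed transesterification of the acetate to methanol, which touches no stereocenter.

Step 11
Reactants: 17 (+)-dihydrorobinetin, (2R,3R)-3,7-dihydroxy-2-(3,4,5-trihydroxyphenyl)chroman-4-one
Product: 18 (2R,3R)-7-(benzyloxy)-3-hydroxy-2-[3,4,5-tris(benzyloxy)phenyl]chroman-4-one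
Conditions: BnBr (4.4 equiv), K2CO3, DMF, rt, argon
Reagents that add atoms: benzyl bromide, BrCc1ccccc1
Why: Williamson ether synthesis on the four phenols only (the secondary C3 alcohol is far less acidic), run at room temperature to spare the base-sensitive flavanonol centers C2 and C3.

Step 12
Reactants: 18 (2R,3R)-7-(benzyloxy)-3-hydroxy-2-[3,4,5-tris(benzyloxy)phenyl]chroman-4-one
Product: 19 (2R,3S,4R)-7-(benzyloxy)-2-[3,4,5-tris(benzyloxy)phenyl]chromane-3,4-diol
Conditions: NaBH4, THF/MeOH, 0 °C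
Reagents that add atoms: none
Why: Borohydride reduction of the C4 ketone, expected to give mainly the 3,4-trans diol, although the C4 configuration is of no consequence because C4 is ionised in the next step.

Step 13
Reactants: 19 (2R,3S,4R)-7-(benzyloxy)-2-[3,4,5-tris(benzyloxy)phenyl]chromane-3,4-diol; 16 penta-O-benzyl-(−)-epigallocatechin
Product: 20 nona-O-benzyl-robinetinidol-(4α→8)-epigallocatechin, (2R,3S,4S)-7-(benzyloxy)-4-[(2R,3R)-5,7-bis(benzyloxy)-3-hydroxy-2-[3,4,5-tris(benzyloxy)phenyl]chroman-8-yl]-2-[3,4,5-tris(benzyloxy)phenyl]chroman-3-ol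
Conditions: 16 (3 equiv), TMSOTf (0.3 equiv), 4 Å molecular sieves, CH2Cl2, −78 to −30 °C
Reagents that add atoms: none
Why: Friedel–Crafts alkylation through the C4 benzylic cation of ring C (stabilised by the para 7-benzyloxy group), which ring D should attack from the face anti to the C3 hydroxyl (3,4-trans, 4α) and through C8, the site flanked by the ring oxygen and not by two benzyloxy groups, with excess 16 holding back higher oligomers.

Step 14
Reactants: 20 nona-O-benzyl-robinetinidol-(4α→8)-epigallocatechin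
Product: 21 robinetinidol-(4α→8)-epigallocatechin (target)
Conditions: H2 (1 atm), Pd(OH)2 on carbon, THF/MeOH/H2O, rt
Reagents that add atoms: none
Why: Hydrogenolysis of all nine benzyl ethers under neutral conditions that should leave the interflavan bond and the two pyran rings intact.

**Compound list**
1 | methyl 3,4,5-tris(benzyloxy)benzoate | COC(=O)c1cc(OCc2ccccc2)c(OCc2ccccc2)c(OCc2ccccc2)c1 | starting material
2 | ethyl 3-oxo-3-[3,4,5-tris(benzyloxy)phenyl]propanoate | CCOC(=O)CC(=O)c1cc(OCc2ccccc2)c(OCc2ccccc2)c(OCc2ccccc2)c1 | intermediate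
3 | ethyl (3S)-3-hydroxy-3-[3,4,5-tris(benzyloxy)phenyl]propanoate | CCOC(=O)C[C@H](O)c1cc(OCc2ccccc2)c(OCc2ccccc2)c(OCc2ccccc2)c1 | intermediate
4 | 5-bromoresorcinol | Oc1cc(O)cc(Br)c1 | starting material
5 | 1-bromo-3,5-bis(benzyloxy)benzene | Brc1cc(OCc2ccccc2)cc(OCc2ccccc2)c1 | intermediate
6 | N-{[2-bromo-4,6-bis(benzyloxy)phenyl]methylidene}-N-methylmethanaminium dichlorophosphate | C[N+](C)=Cc1c(Br)cc(OCc2ccccc2)cc1OCc1ccccc1.[O-]P(=O)(Cl)Cl | intermediate
7 | 2-bromo-4,6-bis(benzyloxy)benzaldehyde | O=Cc1c(Br)cc(OCc2ccccc2)cc1OCc1ccccc1 | intermediate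
8 | [2-bromo-4,6-bis(benzyloxy)phenyl]methanol | OCc1c(Br)cc(OCc2ccccc2)cc1OCc1ccccc1 | intermediate
9 | 1-bromo-2-(bromomethyl)-3,5-bis(benzyloxy)benzene | BrCc1c(Br)cc(OCc2ccccc2)cc1OCc1ccccc1 | intermediate
10 | dilithium alkoxide-enolate of 3 (S at the carbinol carbon) | [Li+].[Li+].CCOC([O-])=C[C@H]([O-])c1cc(OCc2ccccc2)c(OCc2ccccc2)c(OCc2ccccc2)c1 | intermediate
11 | lithium alkoxide of ethyl (2R,3S)-2-[2-bromo-4,6-bis(benzyloxy)benzyl]-3-hydroxy-3-[3,4,5-tris(benzyloxy)phenyl]propanoate | [Li+].CCOC(=O)[C@H](Cc1c(Br)cc(OCc2ccccc2)cc1OCc1ccccc1)[C@H]([O-])c1cc(OCc2ccccc2)c(OCc2ccccc2)c(OCc2ccccc2)c1 | intermediate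
12 | ethyl (2S,3R)-5,7-bis(benzyloxy)-2-[3,4,5-tris(benzyloxy)phenyl]chromane-3-carboxylate | CCOC(=O)[C@@H]1Cc2c(OCc3ccccc3)cc(OCc3ccccc3)cc2O[C@@H]1c1cc(OCc2ccccc2)c(OCc2ccccc2)c(OCc2ccccc2)c1 | intermediate
13 | (2S,3R)-5,7-bis(benzyloxy)-N-methoxy-N-methyl-2-[3,4,5-tris(benzyloxy)phenyl]chromane-3-carboxamide | CON(C)C(=O)[C@@H]1Cc2c(OCc3ccccc3)cc(OCc3ccccc3)cc2O[C@@H]1c1cc(OCc2ccccc2)c(OCc2ccccc2)c(OCc2ccccc2)c1 | intermediate
14 | 1-[(2S,3R)-5,7-bis(benzyloxy)-2-[3,4,5-tris(benzyloxy)phenyl]chroman-3-yl]ethan-1-one | CC(=O)[C@@H]1Cc2c(OCc3ccccc3)cc(OCc3ccccc3)cc2O[C@@H]1c1cc(OCc2ccccc2)c(OCc2ccccc2)c(OCc2ccccc2)c1 | intermediate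
15 | (2R,3R)-5,7-bis(benzyloxy)-2-[3,4,5-tris(benzyloxy)phenyl]chroman-3-yl acetate | CC(=O)O[C@@H]1Cc2c(OCc3ccccc3)cc(OCc3ccccc3)cc2O[C@@H]1c1cc(OCc2ccccc2)c(OCc2ccccc2)c(OCc2ccccc2)c1 | intermediate
16 | (2R,3R)-5,7-bis(benzyloxy)-2-[3,4,5-tris(benzyloxy)phenyl]chroman-3-ol | O[C@@H]1Cc2c(OCc3ccccc3)cc(OCc3ccccc3)cc2O[C@@H]1c1cc(OCc2ccccc2)c(OCc2ccccc2)c(OCc2ccccc2)c1 | intermediate
17 | (+)-dihydrorobinetin, (2R,3R)-3,7-dihydroxy-2-(3,4,5-trihydroxyphenyl)chroman-4-one | Oc1ccc2c(c1)O[C@H](c1cc(O)c(O)c(O)c1)[C@@H](O)C2=O | starting material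
18 | (2R,3R)-7-(benzyloxy)-3-hydroxy-2-[3,4,5-tris(benzyloxy)phenyl]chroman-4-one | C(c1ccccc1)Oc1ccc2c(c1)O[C@H](c1cc(OCc3ccccc3)c(OCc3ccccc3)c(OCc3ccccc3)c1)[C@@H](O)C2=O | intermediate
19 | (2R,3S,4R)-7-(benzyloxy)-2-[3,4,5-tris(benzyloxy)phenyl]chromane-3,4-diol | C(c1ccccc1)Oc1ccc2c(c1)O[C@H](c1cc(OCc3ccccc3)c(OCc3ccccc3)c(OCc3ccccc3)c1)[C@@H](O)[C@@H]2O | intermediate
20 | nona-O-benzyl-robinetinidol-(4α→8)-epigallocatechin | C(c1ccccc1)Oc1ccc2c(c1)O[C@H](c1cc(OCc3ccccc3)c(OCc3ccccc3)c(OCc3ccccc3)c1)[C@@H](O)[C@@H]2c1c(OCc3ccccc3)cc(OCc3ccccc3)c2c1O[C@H](c1cc(OCc3ccccc3)c(OCc3ccccc3)c(OCc3ccccc3)c1)[C@H](O)C2 | intermediate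
21 | robinetinidol-(4α→8)-epigallocatechin | Oc1ccc2c(c1)O[C@H](c1cc(O)c(O)c(O)c1)[C@@H](O)[C@@H]2c1c(O)cc(O)c2c1O[C@H](c1cc(O)c(O)c(O)c1)[C@H](O)C2 | target

**Step count**
Total: 14 steps. Longest linear sequence: 10 steps (3, 4, 5, 6, 7, 8, 9, 10, 13, 14).

**Steps most likely to fail**

Step 7 (proposed new method). What may go wrong is retro-aldol cleavage or base-induced β-elimination of the lithium aldolate 11 while it is warmed with the catalyst, or β-hydride elimination at palladium before C–O reductive elimination. The fallback sets out from 3 and 9 and comes back at 12, and it replaces the domino by two isolated steps of known chemistry. The dianion alkylation is run alone and quenched cold (LiN(iPr)2, THF, −78 to −10 °C; aq. NH4Cl), and the neutral hydroxy ester ethyl (2R,3S)-2-[2-bromo-4,6-bis(benzyloxy)benzyl]-3-hydroxy-3-[3,4,5-tris(benzyloxy)phenyl]propanoate F1 is isolated. Ring F is then closed by palladium-catalysed intramolecular etherification of the free secondary alcohol under a weak heterogeneous base (Pd(OAc)2, 2-(di-tert-butylphosphino)-1,1'-binaphthyl, Cs2CO3, toluene, 60 °C), which should give 12.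

Step 9. What may go wrong is peracid attack on the electron-rich triether ring D, or epimerisation of 14 at C3 before the migration. The fallback sets out from 12 and comes back at 16, and it gives up C3 on purpose and resets it by reduction.
- Saponification (LiOH, THF/H2O) gives (2S,3R)-5,7-bis(benzyloxy)-2-[3,4,5-tris(benzyloxy)phenyl]chromane-3-carboxylic acid F2.
- DCC and N-hydroxypyridine-2-thione give its Barton ester, 2-thioxopyridin-1(2H)-yl (2S,3R)-5,7-bis(benzyloxy)-2-[3,4,5-tris(benzyloxy)phenyl]chromane-3-carboxylate F3.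
- Photolysis under O2 with t-BuSH, then PPh3, gives (2R)-5,7-bis(benzyloxy)-2-[3,4,5-tris(benzyloxy)phenyl]chroman-3-ol F4 as a mixture at C3.
- Dess–Martin periodinane oxidises the mixture to the flavan-3-one (2R)-5,7-bis(benzyloxy)-2-[3,4,5-tris(benzyloxy)phenyl]chroman-3-one F5.
- LiBH(s-Bu)3 (THF, −78 °C) should deliver hydride anti to the C2 aryl group and give the 2,3-cis alcohol 16.

Step 13. What may go wrong is attack through C6 instead of C8 of ring D, attack on the 4β face, or onward condensation of 20 to trimers. The fallback sets out from 17 and 16 and comes back at 21, and it moves the deprotection before the coupling (the classical condensation of the unprotected phenols). 17 is reduced directly (NaBH4, EtOH, 0 °C) to (+)-leucorobinetinidin, (2R,3S,4R)-2-(3,4,5-trihydroxyphenyl)chromane-3,4,7-triol F6. 16 is hydrogenolysed (H2, Pd(OH)2 on carbon, THF/MeOH) to (−)-epigallocatechin F7. F6 is then condensed with excess F7 in 0.1 M aqueous HCl at rt, and 21 should be obtained after chromatography on Sephadex LH-20.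

Further compounds
F1 | step 7 | ethyl (2R,3S)-2-[2-bromo-4,6-bis(benzyloxy)benzyl]-3-hydroxy-3-[3,4,5-tris(benzyloxy)phenyl]propanoate | CCOC(=O)[C@H](Cc1c(Br)cc(OCc2ccccc2)cc1OCc1ccccc1)[C@H](O)c1cc(OCc2ccccc2)c(OCc2ccccc2)c(OCc2ccccc2)c1
F2 | step 9 | (2S,3R)-5,7-bis(benzyloxy)-2-[3,4,5-tris(benzyloxy)phenyl]chromane-3-carboxylic acid | OC(=O)[C@@H]1Cc2c(OCc3ccccc3)cc(OCc3ccccc3)cc2O[C@@H]1c1cc(OCc2ccccc2)c(OCc2ccccc2)c(OCc2ccccc2)c1
F3 | step 9 | 2-thioxopyridin-1(2H)-yl (2S,3R)-5,7-bis(benzyloxy)-2-[3,4,5-tris(benzyloxy)phenyl]chromane-3-carboxylate | S=c1ccccn1OC(=O)[C@@H]1Cc2c(OCc3ccccc3)cc(OCc3ccccc3)cc2O[C@@H]1c1cc(OCc2ccccc2)c(OCc2ccccc2)c(OCc2ccccc2)c1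
F4 | step 9 | (2R)-5,7-bis(benzyloxy)-2-[3,4,5-tris(benzyloxy)phenyl]chroman-3-ol, mixture at C3 | OC1Cc2c(OCc3ccccc3)cc(OCc3ccccc3)cc2O[C@@H]1c1cc(OCc2ccccc2)c(OCc2ccccc2)c(OCc2ccccc2)c1
F5 | step 9 | (2R)-5,7-bis(benzyloxy)-2-[3,4,5-tris(benzyloxy)phenyl]chroman-3-one | O=C1Cc2c(OCc3ccccc3)cc(OCc3ccccc3)cc2O[C@@H]1c1cc(OCc2ccccc2)c(OCc2ccccc2)c(OCc2ccccc2)c1
F6 | step 13 | (+)-leucorobinetinidin, (2R,3S,4R)-2-(3,4,5-trihydroxyphenyl)chromane-3,4,7-triol | Oc1ccc2c(c1)O[C@H](c1cc(O)c(O)c(O)c1)[C@@H](O)[C@@H]2O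
F7 | step 13 | (−)-epigallocatechin, (2R,3R)-2-(3,4,5-trihydroxyphenyl)chromane-3,5,7-triol | O[C@@H]1Cc2c(O)cc(O)cc2O[C@@H]1c1cc(O)c(O)c(O)c1
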